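## Structural features

Target 20 is a 2-arylbenzofuran. Benzo ring A and furan ring B share the C3a–C7a bond, and C2 of ring B is bonded to C1' of a 3,5-dihydroxyphenyl ring C. Ring A carries three contiguous substituents: a CH2–C(=O)–CH(CH3)2 chain on C4, a methoxy group on C5 and a free hydroxyl on C6, with C7 unsubstituted. There is no stereocentre and no stereogenic double bond, so no configuration has to be set or protected. The fragile elements are the electron-rich C2=C3 bond of ring B (oxidants, electrophiles), the three free phenols, the benzylic ketone with its acidic CH2 (enolisation, and cyclodehydration onto O5 if O5 were ever free beside the ketone), and the single methyl ether that must be told apart from three hydroxyls. The real difficulty is the regiochemistry of ring A: a carbon substituent on C4, wedged between the ring fusion and C5, next to an oxygen on C5 that differs from the oxygen on C6. The key step exploits the C4–CH2–C(=O)/C5–O pair: a two-carbon ketene acetal added across a C4≡C5 aryne puts CH2 on C4 and a masked carbonyl on C5, and a later oxygen insertion between C5 and that carbonyl gives the C5–O bond while the carbonyl carbon becomes the ketone carbon of the side chain.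

## Logic of the disconnections

20 ⇒ 19. The three O–isopropyl bonds (O6, O3', O5') are cut. The phenols have to be masked through strong base, peracid and organometallic steps, and secondary alkyl ethers can be removed by a boron trihalide while the primary methyl ether stays. This leaves one global deprotection as the last step; the forward demand is dealkylation that spares the ketone and O5–CH3.

19 ⇒ 18. The C(=O)–CH(CH3)2 bond is cut. This reduces the side chain to an arylacetic acid derivative and an isopropyl nucleophile. The forward step must stop at the ketone and must tolerate the acidic benzylic CH2, which is why an N-methoxy-N-methylamide is the acyl partner.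

18 ⇒ 17 ⇒ 16. The O5–CH3 bond and then the amide C–N bond are cut, leading back to a five-membered aryl lactone that ties O5 to the side-chain carbonyl. The lactone distinguishes O5 from O6 without any protecting-group step: opening it with the amine releases O5 as the only free phenol, which is methylated before a ketone exists.

16 ⇒ 15. The C5–O bond is cut by removing the inserted oxygen, giving the benzocyclobutenone. The forward step must make the aryl carbon C5 migrate, not the benzylic CH2, and must leave the C2=C3 bond alone.

15 ⇒ 14 ⇒ 11 + 12. After unmasking the ketal, the C4–CH2 and C5–C(ketal) bonds are cut together, which removes the four-membered ring and both ring A substituents at once. This is the largest simplification in the plan: 11 has only hydrogen on C4 and bromine on C5. The forward step must generate the C4≡C5 aryne from 11 and add 12 with the CH2 terminus on C4.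

11 ⇒ 5 + 8. The O1–C2 and C2=C3 bonds of ring B are cut, dividing the molecule into a ring A phosphonium salt and a ring C acid. The forward step is an acylation followed by intramolecular olefination and must tolerate the aryl bromide.

5 ⇒ 4 ⇒ 3 ⇒ 2 ⇒ 1. The benzylic C–P bond, the benzylic C–H (alcohol from aldehyde), the C5–Br bond and the O4–isopropyl bond are cut in turn. Bromine is introduced on the salicylaldehyde, where the OH/OR pattern directs it to a single position, so the electron-rich benzofuran never has to be halogenated.

8 ⇒ 6. The two O–isopropyl bonds of ring C are cut, leading to a commodity acid.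

## Other disconnections considered

Alternative 1: The cut is the C3a–C7a bond, so ring A is made last from an open chain. The racemic cyclobutenone A2 (from a squaric ester and an enynyl-metal fragment that already carries ring C and the prenyl group) would be heated. A 4π ring opening gives a dienylketene, a 6π closure joins the ketene carbon (future C7a) to the alkene terminus (future C3a), and tautomerisation gives the alkynyl phenol A1.
- In its favour: every substituent of ring A is fixed by the connectivity of A2, so there is no regiochemical question on an aromatic ring. On this point it is better than the chosen plan, which relies on an electronic bias in the aryne addition and on a migratory preference in the oxygen insertion. The conditions are neutral, and the C7a–OH/C3a–alkyne pair of A1 is set up for closing ring B.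
- Against it here: A2 needs a trisubstituted enynyl organometallic with a skipped diene and the methylation of a hindered tertiary cyclobutenol. After A1 there remain the furan closure, two redox steps to turn the prenyl group into the oxo chain, and deprotection. The prenyl and alkyne units also offer the ketene competing cycloaddition paths.
- Comparison: the pericyclic cascade is mechanistically clean and equal in reliability to the aryne addition, but the route is estimated to be longer and starts from far less accessible materials than 1, 6 and 12.

Alternative 2: The cut is the C2=C3 bond of ring B. The aryl ester aldehyde A4 would be treated with low-valent titanium (TiCl3, Zn), coupling the formyl carbon with the ester carbonyl carbon to give benzofuran A3.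
- In its favour: the ester is made by simple acylation, and the coupling joins the same two carbons as step 6, so in convergence it is the equal of the chosen furan closure. The benzyl ethers would come off by hydrogenolysis, which poses no risk to the methyl ether; on this point it is better than the Lewis acid deprotection of the chosen plan.
- Against it here: A4 presupposes a pentasubstituted salicylaldehyde with prenyl, methoxy and benzyloxy groups already contiguous and differentiated, so the ring A problem is moved into the starting material and not solved. Excess low-valent titanium can cleave the aryl ester or give pinacol-type dimers. The prenyl group again needs two redox steps, and these must precede hydrogenolysis.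
- Comparison: the furan-forming steps are equivalent, but the chosen plan builds the C4/C5 pattern after ring B from a cheap dihydroxybenzaldehyde and is estimated to be shorter overall.

Alternative 3: The cut is C3a–C4, so ring A is built onto a preformed 2-arylfuran. Under Brønsted acid the β-carbon of the furan in A6 (racemic at the methoxy-bearing carbon, which becomes sp2) would attack the 3-oxo group. Dehydration and enolisation would then give the phenol ester A5.
- In its favour: A5 has the acetic ester on C4, methoxy on C5 and a free hydroxyl on C6. The O5/O6 differentiation and the side-chain carbonyl arrive in one step without any oxygen insertion. In oxidation-state economy this is better than the chosen plan, which needs hydrolysis, oxygen insertion, ring opening and methylation to reach the same stage.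
- Against it here: A6 is an α-methoxy 3,5-dioxo ester, prone to enolisation, retro-Claisen cleavage and self-condensation, and its assembly by successive acylations is uncertain. The 2,5-disubstituted furan can be opened hydrolytically by the same acid that must drive the cyclodehydration. The C6 phenol would need protection before the Grignard step.
- Comparison: the ring-forming event is more direct, but the precursor is harder to make and handle than 11. The steps saved after the key step are likely to be spent before it, so no advantage in step count is expected.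

Key step: step 7

Remark on the structures: bromine on C5 with the only ortho hydrogen on C4, the CH2 of the cycloadduct on C4 and its ketal carbon on C5 are mutually consistent and map onto the C4–CH2C(=O)/C5–O pattern of 20, so no structure had to be corrected.

Remark on the precursor design: isopropyl ethers are kept on all three phenols because they withstand NaNH2, peracid, AlMe3 and Grignard reagents and can be removed beside a methyl ether. The acetal 12 is used in excess so that it outcompetes amide ion for the aryne.

Assumption: moracin Q is taken to be the achiral structure 20 of the compound list.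

## Route

Step 1
Reactants: 1 2,4-dihydroxybenzaldehyde
Product: 2 2-hydroxy-4-(propan-2-yloxy)benzaldehyde
Conditions: i-PrBr, CsHCO3, MeCN, 80 °C
Reagents that add atoms: 2-bromopropane, CC(C)Br
Why: Williamson etherification; the 2-OH is hydrogen-bonded to the formyl group and is the weaker acid, so the mild hydrogencarbonate base should ionise and alkylate only the 4-OH.

Step 2
Reactants: 2 2-hydroxy-4-(propan-2-yloxy)benzaldehyde
Product: 3 5-bromo-2-hydroxy-4-(propan-2-yloxy)benzaldehyde
Conditions: NBS, MeCN, 0 °C to rt
Reagents that add atoms: N-bromosuccinimide, O=C1CCC(=O)N1Br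
Why: Electrophilic aromatic bromination; C5 is para to the free OH, ortho to the ether and unhindered, whereas C3 lies between two oxygen substituents, so monobromination should occur at C5.

Step 3
Reactants: 3 5-bromo-2-hydroxy-4-(propan-2-yloxy)benzaldehyde
Product: 4 4-bromo-2-(hydroxymethyl)-5-(propan-2-yloxy)phenol
Conditions: NaBH4, MeOH, 0 °C
Reagents that add atoms: none
Why: Hydride reduction of the aldehyde to the benzylic alcohol; the aryl bromide and the ether are inert to NaBH4.

Step 4
Reactants: 4 4-bromo-2-(hydroxymethyl)-5-(propan-2-yloxy)phenol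
Product: 5 [5-bromo-2-hydroxy-4-(propan-2-yloxy)benzyl]triphenylphosphonium bromide
Conditions: PPh3·HBr, MeCN, 80 °C
Reagents that add atoms: triphenylphosphine hydrobromide, [PH+](c1ccccc1)(c1ccccc1)c1ccccc1.[Br-]
Why: Acid-promoted substitution of an ortho-hydroxybenzyl alcohol by PPh3 through the ortho-quinone methide, the standard entry to 2-hydroxybenzylphosphonium salts; the buffered acidity should not cleave the aryl ether.

Step 5
Reactants: 6 3,5-dihydroxybenzoic acid
Product: 8 3,5-di(propan-2-yloxy)benzoic acid, via isopropyl ester 7 (not isolated)
Conditions: i-PrBr, K2CO3, DMF, 80 °C; then NaOH, MeOH/H2O, 70 °C; aq. HCl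
Reagents that add atoms: 2-bromopropane, CC(C)Br; sodium hydroxide, [Na+].[OH-]
Why: Exhaustive Williamson alkylation of both phenols and the carboxylate, then saponification of the isopropyl ester in the same flask; the aryl ethers are stable to hydroxide.

Step 6
Reactants: 8 3,5-di(propan-2-yloxy)benzoic acid; 5 [5-bromo-2-hydroxy-4-(propan-2-yloxy)benzyl]triphenylphosphonium bromide
Product: 11 5-bromo-2-[3,5-di(propan-2-yloxy)phenyl]-6-(propan-2-yloxy)-1-benzofuran, via acyl chloride 9 (not isolated), via O-aroyl phosphonium bromide 10 (not isolated)
Conditions: 8, (COCl)2, cat. DMF, CH2Cl2, rt; evaporate; then 5, Et3N, toluene, 110 °C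
Reagents that add atoms: none
Why: Intramolecular Wittig benzofuran synthesis: the phenol is O-acylated by 9 (O1–C2), Et3N then forms the benzylic ylide, which attacks the neighbouring ester carbonyl and expels Ph3PO to form C2=C3; the bromide and the ethers are spectators.

Step 7
Reactants: 11 5-bromo-2-[3,5-di(propan-2-yloxy)phenyl]-6-(propan-2-yloxy)-1-benzofuran; 12 1,1-diethoxyethene
Product: 14 4,5-cyclobuta-fused 2-[3,5-di(propan-2-yloxy)phenyl]-6-(propan-2-yloxy)-1-benzofuran diethyl ketal (ring CH2 on C4; C(OEt)2 on C5), via 4,5-benzofuranyne 13 (not isolated)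
Conditions: NaNH2 (4 equiv), 12 (5 equiv), THF, 65 °C; then aq. NH4Cl
Reagents that add atoms: none
Why: NaNH2 removes C4–H, the only hydrogen ortho to bromine, and loss of bromide gives aryne 13; deprotonation at C3, C7 or ring C is reversible and unproductive because no leaving group is adjacent. The nucleophilic CH2 terminus of 12 attacks C4 and the resulting C5 aryl anion closes onto the diethoxycarbenium carbon, a stepwise polar [2+2] whose ring closure is a 4-exo-trig attack that forms the four-membered ring fused at C4–C5. The closest known reaction type is the [2+2] cycloaddition of 3-alkoxybenzynes, generated from bromoanisoles with NaNH2, with ketene acetals to give benzocyclobutenone ketals; arynes fused to five-membered heterocycles at these positions are established intermediates. No stereocentre is formed. The selectivity needed is regiochemical: the σ-withdrawing C6 isopropoxy group distorts the aryne so that C4 is the more electrophilic carbon and stabilises the charge developing at C5, which should outweigh the smaller opposite bias of the fused furan ring. Chemoselectivity between 12 and amide ion as aryne traps is addressed by the large excess of 12. The isopropyl ethers are inert to NaNH2 and the ketal product is stable to base.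

Step 8
Reactants: 14 4,5-cyclobuta-fused 2-[3,5-di(propan-2-yloxy)phenyl]-6-(propan-2-yloxy)-1-benzofuran diethyl ketal
Product: 15 benzocyclobutenone: four-membered ketone fused at C4–C5 of 2-[3,5-di(propan-2-yloxy)phenyl]-6-(propan-2-yloxy)-1-benzofuran (CH2 on C4; C=O on C5)
Conditions: 1 M aq. HCl, THF, rt
Reagents that add atoms: water, O
Why: Acid-catalysed ketal hydrolysis; aryl isopropyl ethers and the benzofuran tolerate dilute aqueous acid at room temperature, and the strained ketone is not exposed to base or nucleophiles.

Step 9
Reactants: 15 benzocyclobutenone fused at C4–C5 (CH2 on C4; C=O on C5)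
Product: 16 five-membered aryl lactone of 2-{2-[3,5-di(propan-2-yloxy)phenyl]-5-hydroxy-6-(propan-2-yloxy)-1-benzofuran-4-yl}acetic acid (O5–C(=O)–CH2–C4)
Conditions: mCPBA (1.1 equiv), NaHCO3, CH2Cl2, 0 °C
Reagents that add atoms: 3-chloroperoxybenzoic acid, OOC(=O)c1cccc(Cl)c1
Why: Baeyer–Villiger oxidation of a strained four-membered ketone, which reacts with peracid at low temperature; the migrating aryl carbon C5 has an ortho alkoxy group and a para ring oxygen (O1 through C7a), which should make it a much better migrating group than the primary benzylic CH2, and the cold, buffered, near-stoichiometric conditions are chosen to spare the C2=C3 bond.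

Step 10
Reactants: 16 five-membered aryl lactone (O5–C(=O)–CH2–C4)
Product: 17 2-{2-[3,5-di(propan-2-yloxy)phenyl]-5-hydroxy-6-(propan-2-yloxy)-1-benzofuran-4-yl}-N-methoxy-N-methylacetamide
Conditions: MeNH(OMe)·HCl, AlMe3, CH2Cl2, 0 °C to rt; cold aq. HCl work-up
Reagents that add atoms: N,O-dimethylhydroxylamine hydrochloride, CNOC.Cl
Why: Weinreb aminolysis of a lactone with the aluminium amide formed from AlMe3 and the amine salt; the aryl ester is a reactive acyl donor, and opening releases O5 as the only free phenol in the molecule.

Step 11
Reactants: 17 2-{2-[3,5-di(propan-2-yloxy)phenyl]-5-hydroxy-6-(propan-2-yloxy)-1-benzofuran-4-yl}-N-methoxy-N-methylacetamide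
Product: 18 2-{2-[3,5-di(propan-2-yloxy)phenyl]-5-methoxy-6-(propan-2-yloxy)-1-benzofuran-4-yl}-N-methoxy-N-methylacetamide
Conditions: MeI, K2CO3, acetone, rt
Reagents that add atoms: iodomethane, CI
Why: Williamson methylation of the single free phenol, which fixes the O5-methyl/O6-isopropyl differentiation; carbonate does not deprotonate the amide α-CH2, and methylating before the ketone exists excludes cyclodehydration onto O5.

Step 12
Reactants: 18 2-{2-[3,5-di(propan-2-yloxy)phenyl]-5-methoxy-6-(propan-2-yloxy)-1-benzofuran-4-yl}-N-methoxy-N-methylacetamide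
Product: 19 1-{2-[3,5-di(propan-2-yloxy)phenyl]-5-methoxy-6-(propan-2-yloxy)-1-benzofuran-4-yl}-3-methylbutan-2-one
Conditions: i-PrMgCl (2.5 equiv), THF, −10 to 0 °C; aq. NH4Cl
Reagents that add atoms: isopropylmagnesium chloride, CC(C)[Mg]Cl
Why: Weinreb ketone synthesis; the Grignard reagent adds once to give a magnesium chelate that collapses to the ketone only on aqueous work-up, so no tertiary alcohol should form.

Step 13
Reactants: 19 1-{2-[3,5-di(propan-2-yloxy)phenyl]-5-methoxy-6-(propan-2-yloxy)-1-benzofuran-4-yl}-3-methylbutan-2-one
Product: 20 moracin Q, 1-[2-(3,5-dihydroxyphenyl)-6-hydroxy-5-methoxy-1-benzofuran-4-yl]-3-methylbutan-2-one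
Conditions: BCl3, CH2Cl2, −78 to 0 °C; then H2O
Reagents that add atoms: none
Why: Lewis acid dealkylation of aryl isopropyl ethers; BCl3 coordinates the ether oxygen and chloride removes the secondary alkyl group in an SN1-like step that is much slower for a primary methyl ether at low temperature, so O5–CH3 should survive.

## Compound list

1 | 2,4-dihydroxybenzaldehyde | O=Cc1ccc(O)cc1O | starting material
2 | 2-hydroxy-4-(propan-2-yloxy)benzaldehyde | CC(C)Oc1ccc(C=O)c(O)c1 | intermediate
3 | 5-bromo-2-hydroxy-4-(propan-2-yloxy)benzaldehyde | CC(C)Oc1cc(O)c(C=O)cc1Br | intermediate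
4 | 4-bromo-2-(hydroxymethyl)-5-(propan-2-yloxy)phenol | CC(C)Oc1cc(O)c(CO)cc1Br | intermediate
5 | [5-bromo-2-hydroxy-4-(propan-2-yloxy)benzyl]triphenylphosphonium bromide | CC(C)Oc1cc(O)c(C[P+](c2ccccc2)(c2ccccc2)c2ccccc2)cc1Br.[Br-] | intermediate
6 | 3,5-dihydroxybenzoic acid | OC(=O)c1cc(O)cc(O)c1 | starting material
7 | propan-2-yl 3,5-di(propan-2-yloxy)benzoate | CC(C)OC(=O)c1cc(OC(C)C)cc(OC(C)C)c1 | intermediate
8 | 3,5-di(propan-2-yloxy)benzoic acid | CC(C)Oc1cc(OC(C)C)cc(c1)C(=O)O | intermediate
9 | 3,5-di(propan-2-yloxy)benzoyl chloride | CC(C)Oc1cc(OC(C)C)cc(c1)C(=O)Cl | intermediate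
10 | [5-bromo-2-{[3,5-di(propan-2-yloxy)benzoyl]oxy}-4-(propan-2-yloxy)benzyl]triphenylphosphonium bromide | CC(C)Oc1cc(OC(=O)c2cc(OC(C)C)cc(OC(C)C)c2)c(C[P+](c2ccccc2)(c2ccccc2)c2ccccc2)cc1Br.[Br-] | intermediate
11 | 5-bromo-2-[3,5-di(propan-2-yloxy)phenyl]-6-(propan-2-yloxy)-1-benzofuran | CC(C)Oc1cc2oc(-c3cc(OC(C)C)cc(OC(C)C)c3)cc2cc1Br | intermediate
12 | 1,1-diethoxyethene | C=C(OCC)OCC | starting material
13 | 4,5-didehydro-2-[3,5-di(propan-2-yloxy)phenyl]-6-(propan-2-yloxy)-1-benzofuran (C4≡C5 aryne) | CC(C)OC1=CC2=C(C=C(O2)c2cc(OC(C)C)cc(OC(C)C)c2)C#C1 | intermediate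
14 | 4,5-cyclobuta-fused 2-[3,5-di(propan-2-yloxy)phenyl]-6-(propan-2-yloxy)-1-benzofuran diethyl ketal (ring CH2 on C4; C(OEt)2 on C5) | CCOC1(OCC)Cc2c1c(OC(C)C)cc1oc(-c3cc(OC(C)C)cc(OC(C)C)c3)cc21 | intermediate
15 | benzocyclobutenone fused at C4–C5 of 2-[3,5-di(propan-2-yloxy)phenyl]-6-(propan-2-yloxy)-1-benzofuran (CH2 on C4; C=O on C5) | O=C1Cc2c1c(OC(C)C)cc1oc(-c3cc(OC(C)C)cc(OC(C)C)c3)cc21 | intermediate
16 | five-membered aryl lactone of 2-{2-[3,5-di(propan-2-yloxy)phenyl]-5-hydroxy-6-(propan-2-yloxy)-1-benzofuran-4-yl}acetic acid (O5–C(=O)–CH2–C4) | O=C1Cc2c(O1)c(OC(C)C)cc1oc(-c3cc(OC(C)C)cc(OC(C)C)c3)cc21 | intermediate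
17 | 2-{2-[3,5-di(propan-2-yloxy)phenyl]-5-hydroxy-6-(propan-2-yloxy)-1-benzofuran-4-yl}-N-methoxy-N-methylacetamide | CON(C)C(=O)Cc1c(O)c(OC(C)C)cc2oc(-c3cc(OC(C)C)cc(OC(C)C)c3)cc12 | intermediate
18 | 2-{2-[3,5-di(propan-2-yloxy)phenyl]-5-methoxy-6-(propan-2-yloxy)-1-benzofuran-4-yl}-N-methoxy-N-methylacetamide | CON(C)C(=O)Cc1c(OC)c(OC(C)C)cc2oc(-c3cc(OC(C)C)cc(OC(C)C)c3)cc12 | intermediate
19 | 1-{2-[3,5-di(propan-2-yloxy)phenyl]-5-methoxy-6-(propan-2-yloxy)-1-benzofuran-4-yl}-3-methylbutan-2-one | CC(C)C(=O)Cc1c(OC)c(OC(C)C)cc2oc(-c3cc(OC(C)C)cc(OC(C)C)c3)cc12 | intermediate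
20 | moracin Q, 1-[2-(3,5-dihydroxyphenyl)-6-hydroxy-5-methoxy-1-benzofuran-4-yl]-3-methylbutan-2-one | COc1c(O)cc2oc(-c3cc(O)cc(O)c3)cc2c1CC(=O)C(C)C | target

## Step count and least certain steps

Total: 13 steps. Longest linear sequence: 12 steps (steps 1–4 and 6–13); the ring C branch is step 5.

Step 7 (key step). The most likely failures are loss of regiocontrol (attack of the acetal carbon at C5, which the furan fusion favours), capture of the aryne by amide ion before 12 adds, or sluggish deprotonation at C4. The fallback avoids the aryne and brings in O5 before the carbon chain.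
- From 11, bromine–lithium exchange (n-BuLi, THF, −78 °C), B(OMe)3 and oxidative work-up (H2O2, NaOH) should give the C5 phenol F1.
- O-Alkylation with tert-butyl 2-methylbut-3-en-2-yl carbonate and catalytic Pd(PPh3)4 (zerovalent palladium) in THF should give the tertiary allyl ether F2.
- Aromatic Claisen rearrangement (toluene, 110 °C) can deliver the allyl terminus only to C4, because C6 is blocked, and should give the 4-prenyl-5-hydroxy compound F3.
- Methylation (MeI, K2CO3, acetone) gives the 5-methoxy-4-prenyl compound F4.
- Hydroboration–oxidation (BH3·THF, 0 °C; then H2O2, NaOH) should give the racemic secondary alcohol F5.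
- Oxidation with Dess–Martin periodinane returns to the route at 19.

Step 9. The most likely failures are epoxidation of the electron-rich C2=C3 bond by the electrophilic peracid and migration of the benzylic CH2 in place of the aryl carbon. The fallback uses a nucleophilic oxidant and never makes the lactone.
- From 15, alkaline hydrogen peroxide (H2O2, NaOH, THF/MeOH, 0 °C) adds hydroperoxide only to the strained carbonyl. After rearrangement, saponification in situ and acidification it should give the ring-opened hydroxy acid F6.
- Exhaustive methylation (MeI, K2CO3, DMF) gives the methyl ester methyl ether F7.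
- Aminolysis of the ester (MeNH(OMe)·HCl, i-PrMgCl, THF, −20 °C) returns to the route at 18, bypassing 16 and 17.
- If the benzylic carbon migrates whatever the oxidant, the phenol-first sequence given for step 7 reaches 19 without any oxygen insertion.

Step 12. The most likely failures are deprotonation of the acidic benzylic CH2 by the basic, hindered Grignard reagent (18 returns on work-up) and hydride transfer from the isopropyl group. The fallback changes the nucleophile to an sp2 carbon and sets the isopropyl group by hydrogenation.
- From 18, isopropenylmagnesium bromide (THF, 0 °C), which is less basic and cannot donate hydride, should give the isopropenyl ketone F8.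
- Hydrogenation of its 1,1-disubstituted C=C (H2, catalytic RhCl(PPh3)3, benzene/EtOH, rt), which should leave the benzofuran and the ketone untouched, returns to the route at 19.

Step 13. The most likely failures are engagement of the ketone by the Lewis acid (boron enolate formation, aldol-type self-condensation), re-alkylation of the very electron-rich ring C by the departing isopropyl group, and onset of cleavage of the C5 methyl ether on prolonged exposure through chelation with O6. The fallback deprotects before the ketone exists.
- From 18, BCl3 (CH2Cl2, −78 to 0 °C) should give the triphenol Weinreb amide F9.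
- Excess i-PrMgCl (THF, 0 °C to rt; the first three equivalents form magnesium phenoxides, which also deactivate the rings) followed by aqueous NH4Cl should give 20 directly.

## Further compounds

F1 | step 7 | 2-[3,5-di(propan-2-yloxy)phenyl]-6-(propan-2-yloxy)-1-benzofuran-5-ol | CC(C)Oc1cc2oc(-c3cc(OC(C)C)cc(OC(C)C)c3)cc2cc1O
F2 | step 7 | 2-[3,5-di(propan-2-yloxy)phenyl]-5-[(2-methylbut-3-en-2-yl)oxy]-6-(propan-2-yloxy)-1-benzofuran | CC(C)Oc1cc2oc(-c3cc(OC(C)C)cc(OC(C)C)c3)cc2cc1OC(C)(C)C=C
F3 | step 7 | 2-[3,5-di(propan-2-yloxy)phenyl]-4-(3-methylbut-2-en-1-yl)-6-(propan-2-yloxy)-1-benzofuran-5-ol | CC(C)Oc1cc2oc(-c3cc(OC(C)C)cc(OC(C)C)c3)cc2c(CC=C(C)C)c1O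
F4 | step 7 | 2-[3,5-di(propan-2-yloxy)phenyl]-5-methoxy-4-(3-methylbut-2-en-1-yl)-6-(propan-2-yloxy)-1-benzofuran | CC(C)Oc1cc2oc(-c3cc(OC(C)C)cc(OC(C)C)c3)cc2c(CC=C(C)C)c1OC
F5 | step 7 | rac-1-{2-[3,5-di(propan-2-yloxy)phenyl]-5-methoxy-6-(propan-2-yloxy)-1-benzofuran-4-yl}-3-methylbutan-2-ol | CC(C)C(O)Cc1c(OC)c(OC(C)C)cc2oc(-c3cc(OC(C)C)cc(OC(C)C)c3)cc12
F6 | step 9 | 2-{2-[3,5-di(propan-2-yloxy)phenyl]-5-hydroxy-6-(propan-2-yloxy)-1-benzofuran-4-yl}acetic acid | OC(=O)Cc1c(O)c(OC(C)C)cc2oc(-c3cc(OC(C)C)cc(OC(C)C)c3)cc12
F7 | step 9 | methyl 2-{2-[3,5-di(propan-2-yloxy)phenyl]-5-methoxy-6-(propan-2-yloxy)-1-benzofuran-4-yl}acetate | COC(=O)Cc1c(OC)c(OC(C)C)cc2oc(-c3cc(OC(C)C)cc(OC(C)C)c3)cc12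
F8 | step 12 | 1-{2-[3,5-di(propan-2-yloxy)phenyl]-5-methoxy-6-(propan-2-yloxy)-1-benzofuran-4-yl}-3-methylbut-3-en-2-one | CC(=C)C(=O)Cc1c(OC)c(OC(C)C)cc2oc(-c3cc(OC(C)C)cc(OC(C)C)c3)cc12
F9 | step 13 | 2-[2-(3,5-dihydroxyphenyl)-6-hydroxy-5-methoxy-1-benzofuran-4-yl]-N-methoxy-N-methylacetamide | CON(C)C(=O)Cc1c(OC)c(O)cc2oc(-c3cc(O)cc(O)c3)cc12
A1 | alternative 1 | 2-{[3,5-di(propan-2-yloxy)phenyl]ethynyl}-4-methoxy-3-(3-methylbut-2-en-1-yl)-5-(propan-2-yloxy)phenol | Oc1cc(OC(C)C)c(OC)c(CC=C(C)C)c1C#Cc1cc(OC(C)C)cc(OC(C)C)c1
A2 | alternative 1 | rac-4-{(3E)-1-[3,5-di(propan-2-yloxy)phenyl]-7-methylocta-3,6-dien-1-yn-4-yl}-4-methoxy-3-(propan-2-yloxy)cyclobut-2-en-1-one | O=C1C=C(OC(C)C)C1(OC)/C(CC=C(C)C)=C/C#Cc1cc(OC(C)C)cc(OC(C)C)c1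
A3 | alternative 2 | 6-(benzyloxy)-2-[3,5-bis(benzyloxy)phenyl]-5-methoxy-4-(3-methylbut-2-en-1-yl)-1-benzofuran | COc1c(OCc2ccccc2)cc2oc(-c3cc(OCc4ccccc4)cc(OCc4ccccc4)c3)cc2c1CC=C(C)C
A4 | alternative 2 | 5-(benzyloxy)-2-formyl-4-methoxy-3-(3-methylbut-2-en-1-yl)phenyl 3,5-bis(benzyloxy)benzoate | COc1c(OCc2ccccc2)cc(OC(=O)c2cc(OCc3ccccc3)cc(OCc3ccccc3)c2)c(C=O)c1CC=C(C)C
A5 | alternative 3 | methyl 2-{2-[3,5-bis(benzyloxy)phenyl]-6-hydroxy-5-methoxy-1-benzofuran-4-yl}acetate | COC(=O)Cc1c(OC)c(O)cc2oc(-c3cc(OCc4ccccc4)cc(OCc4ccccc4)c3)cc12
A6 | alternative 3 | rac-methyl 6-{5-[3,5-bis(benzyloxy)phenyl]furan-2-yl}-4-methoxy-3,5-dioxohexanoate | COC(=O)CC(=O)C(OC)C(=O)Cc1ccc(-c2cc(OCc3ccccc3)cc(OCc3ccccc3)c2)o1
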